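**Strategy.** The oxane ring is traced back to a δ-lactone whose C2 is still a carbonyl, and this ring is closed by an aldol bond between C3 and the carbinol carbon C4. The key step exploits the fact that C3 lies between C4–OH and the exocyclic allylic stereocentre C3′ of the heptenyl chain: rhodium-catalysed addition of a styrylboronic acid to an acyclic enoate ester of a β-hydroxy aldehyde creates C3′ and an ester enolate at C3, which closes the ring on the C4 aldehyde, fixing C3′, C3 and C4 in one operation. Both halves of the precursor come from one homoallylic alcohol, whose single catalytically set centre becomes C6 and C5′.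

Key step: step 8

Numbering and abbreviations: oxane O1, C2–C6; heptenyl chain C1′–C7′, attached through C3′; TBS = tert-butyldimethylsilyl.

Assumption: the (R)-BINOL/Ti(OiPr)4 allylation is taken to attack the Re face of the aliphatic aldehyde and the (S)-BINAP/rhodium alkenylation the α-Si face of the (E)-enoate, as the accepted models for aliphatic aldehydes and crotonates predict; the antipodal ligand would be used if either sense proved opposite.

**Route**

Step 1
Reactants: 1 tert-butyl(4-iodophenoxy)dimethylsilane; 2 prop-2-en-1-ol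
Product: 3 3-[4-(TBS-oxy)phenyl]propanal
Conditions: Pd(OAc)2 (3 mol%), Bu4NCl, NaHCO3, DMF, 40 °C
Reagents that add atoms: none
Why: Heck arylation of allyl alcohol under Jeffery conditions, in which the arylpalladium adds to the terminal carbon and β-hydride elimination toward the carbinol gives the enol and hence the aldehyde; no stereocentre is formed.

Step 2
Reactants: 3 3-[4-(TBS-oxy)phenyl]propanal; 4 allyltributylstannane
Product: 5 (S)-1-[4-(TBS-oxy)phenyl]hex-5-en-3-ol
Conditions: (R)-BINOL (10 mol%), Ti(OiPr)4 (10 mol%), 4 Å MS, CH2Cl2, −20 °C; aq. NaHCO3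
Reagents that add atoms: none
Why: Keck asymmetric allylation, in which the BINOL–titanium Lewis acid should direct the allyl group to the Re face of the aldehyde and so set the (S) carbinol that later becomes both C6 and C5′.

Step 3
Reactants: 5 (S)-1-[4-(TBS-oxy)phenyl]hex-5-en-3-ol
Product: 6 (S)-3-(TBS-oxy)-1-[4-(TBS-oxy)phenyl]hex-5-ene
Conditions: TBSCl, imidazole, DMF, rt
Reagents that add atoms: tert-butyldimethylsilyl chloride, CC(C)(C)[Si](C)(C)Cl
Why: Standard silylation of a secondary alcohol; the stereocentre is not touched.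

Step 4
Reactants: 6 (S)-3-(TBS-oxy)-1-[4-(TBS-oxy)phenyl]hex-5-ene; 7 acrylic acid
Product: 8 (2E,5S)-5-(TBS-oxy)-7-[4-(TBS-oxy)phenyl]hept-2-enoic acid
Conditions: second-generation Grubbs catalyst RuCl2(=CHPh)(PCy3)(H2IMes) (3 mol%), 7 (3 equiv), CH2Cl2, 40 °C
Reagents that add atoms: none
Why: Olefin cross-metathesis between a readily dimerising terminal alkene and an electron-poor acrylic partner, which should give the (E)-enoic acid under thermodynamic control.

Step 5
Reactants: 8 (2E,5S)-5-(TBS-oxy)-7-[4-(TBS-oxy)phenyl]hept-2-enoic acid; 5 (S)-1-[4-(TBS-oxy)phenyl]hex-5-en-3-ol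
Product: 9 (3S)-1-[4-(TBS-oxy)phenyl]hex-5-en-3-yl (2E,5S)-5-(TBS-oxy)-7-[4-(TBS-oxy)phenyl]hept-2-enoate
Conditions: DCC, DMAP (cat.), CH2Cl2, 0 °C to rt
Reagents that add atoms: none
Why: Steglich esterification with retention at the carbinol; because both partners stem from the same enantiomer of 5, residual minor enantiomer should end up in a separable diastereomer.

Step 6
Reactants: 9 (3S)-1-[4-(TBS-oxy)phenyl]hex-5-en-3-yl (2E,5S)-5-(TBS-oxy)-7-[4-(TBS-oxy)phenyl]hept-2-enoate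
Product: 11 (3S)-1-oxo-5-[4-(TBS-oxy)phenyl]pentan-3-yl (2E,5S)-5-(TBS-oxy)-7-[4-(TBS-oxy)phenyl]hept-2-enoate, via secondary ozonide 10 (not isolated)
Conditions: O3, CH2Cl2, −78 °C, Sudan Red 7B as end-point indicator; then PPh3, −78 °C to rt; used without chromatography
Reagents that add atoms: ozone, [O-][O+]=O
Why: Ozonolysis with reductive work-up, in which electrophilic ozone should consume the electron-rich monosubstituted alkene before the conjugated enoate, the dye marking the end point.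

Step 7
Reactants: 12 tert-butyl(4-ethynylphenoxy)dimethylsilane
Product: 14 [(E)-2-[4-(TBS-oxy)phenyl]ethenyl]boronic acid, via catechol boronate 13 (not isolated)
Conditions: catecholborane, THF, 70 °C; then H2O, rt
Reagents that add atoms: catecholborane, B1Oc2ccccc2O1; water, O
Why: Syn, anti-Markovnikov hydroboration of the terminal alkyne fixes the (E) geometry, and hydrolysis of the catechol ester gives the boronic acid.

Step 8
Reactants: 11 (3S)-1-oxo-5-[4-(TBS-oxy)phenyl]pentan-3-yl (2E,5S)-5-(TBS-oxy)-7-[4-(TBS-oxy)phenyl]hept-2-enoate; 14 [(E)-2-[4-(TBS-oxy)phenyl]ethenyl]boronic acid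
Product: 16 (3S,4S,6S)-4-hydroxy-3-[(1E,3S,5S)-5-(TBS-oxy)-1,7-bis[4-(TBS-oxy)phenyl]hept-1-en-3-yl]-6-[2-[4-(TBS-oxy)phenyl]ethyl]oxan-2-one, via rhodium enolate 15 (not isolated)
Conditions: [Rh(OH)((S)-binap)]2 (3 mol%), 14 (2 equiv), dioxane/H2O (20:1), 40 °C
Reagents that add atoms: none
Why: Proposed new method: transmetalation of 14 to the hydroxorhodium complex gives a styryl–rhodium species (monovalent rhodium) that inserts the s-cis (E)-enoate to form the O-bound (Z)-enolate 15, which adds to the tethered aldehyde and is released by the next boronic acid; the closest known reactions are the Hayashi–Miyaura alkenylation of enoates and the rhodium-catalysed conjugate addition–aldol cyclisation of keto-enones, here extended to an ester-tethered enoate–aldehyde. The oxan-2-one ring closes in a 6-(enolendo)-exo-trig aldol that forms the C3–C4 bond. C3′ is set by the catalyst, (S)-BINAP directing the styryl group to the α-Si face of the enoate. C3 and C4 are set by the C6 stereocentre through a chair-like Zimmerman–Traxler transition state in which rhodium bridges the enolate and aldehyde oxygens, so that the C4–O bond is axial while the arylethyl group at C6 and the C3 substituent of the (Z)-enolate are equatorial, which should give the 3,4-cis-4,6-trans lactone. The step needs 1,4-addition to the enoate to outrun 1,2-addition of the alkenylrhodium to the aliphatic aldehyde, which the bisphosphine ligand, the low temperature and the high conjugate reactivity of alkenylboronic acids should secure. It also needs aldolisation to outrun protonation of 15, which the intramolecular six-membered closure and the low water content favour.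

Step 9
Reactants: 16 the 4-hydroxy lactone
Product: 17 (3S,4S,6S)-4-(TBS-oxy)-3-[(1E,3S,5S)-5-(TBS-oxy)-1,7-bis[4-(TBS-oxy)phenyl]hept-1-en-3-yl]-6-[2-[4-(TBS-oxy)phenyl]ethyl]oxan-2-one
Conditions: TBSOTf, 2,6-lutidine, CH2Cl2, −78 to 0 °C
Reagents that add atoms: tert-butyldimethylsilyl triflate, CC(C)(C)[Si](C)(C)OS(=O)(=O)C(F)(F)F
Why: Silylation of the hindered axial alcohol with the reactive triflate prevents retro-aldol opening and alkoxide chemistry in the next step.

Step 10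
Reactants: 17 the silylated lactone; 18 (4-bromophenoxy)(tert-butyl)dimethylsilane
Product: 19 (3S,4S,6S)-4-(TBS-oxy)-2-[4-(TBS-oxy)phenyl]-3-[(1E,3S,5S)-5-(TBS-oxy)-1,7-bis[4-(TBS-oxy)phenyl]hept-1-en-3-yl]-6-[2-[4-(TBS-oxy)phenyl]ethyl]oxan-2-ol (anomer mixture)
Conditions: 18, n-BuLi, THF, −78 °C; then 17, −78 °C; aq. NH4Cl
Reagents that add atoms: none
Why: Bromine–lithium exchange gives the aryllithium, which adds once to the δ-lactone because the tetrahedral lithium hemiketalate is stable at −78 °C, as in aryl C-glycoside synthesis from lactones.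

Step 11
Reactants: 19 the lactol
Product: 21 (2S,3R,4S,6S)-4-(TBS-oxy)-2-[4-(TBS-oxy)phenyl]-3-[(1E,3S,5S)-5-(TBS-oxy)-1,7-bis[4-(TBS-oxy)phenyl]hept-1-en-3-yl]-6-[2-[4-(TBS-oxy)phenyl]ethyl]oxane, via oxocarbenium triflate 20 (not isolated)
Conditions: Et3SiH (3 equiv), Me3SiOTf (0.2 equiv), CH2Cl2, −78 °C
Reagents that add atoms: none
Why: Ionic reduction of the lactol, in which the aryl-stabilised oxocarbenium ion takes hydride along the axial trajectory of the half-chair with the C3 and C6 substituents pseudo-equatorial, placing the aryl group equatorial (2,6-cis, 2,3-trans); the descriptor at C3 changes only because of CIP priorities.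

Step 12
Reactants: 21 the hexasilyl ether
Product: 22 blepharocalyxin C
Conditions: Bu4NF (excess), AcOH, THF, 0 °C to rt
Reagents that add atoms: none
Why: Fluoride cleaves the four aryl and two secondary alkyl silyl ethers, and the acetic acid buffer should keep phenoxide-induced opening of the benzylic ether in check.

**Compound list**

1 | tert-butyl(4-iodophenoxy)dimethylsilane | CC(C)(C)[Si](C)(C)Oc1ccc(I)cc1 | starting material
2 | prop-2-en-1-ol (allyl alcohol) | C=CCO | starting material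
3 | 3-[4-(tert-butyldimethylsilyloxy)phenyl]propanal | CC(C)(C)[Si](C)(C)Oc1ccc(CCC=O)cc1 | intermediate
4 | allyltributylstannane | C=CC[Sn](CCCC)(CCCC)CCCC | starting material
5 | (S)-1-[4-(TBS-oxy)phenyl]hex-5-en-3-ol | C=CC[C@@H](O)CCc1ccc(O[Si](C)(C)C(C)(C)C)cc1 | intermediate
6 | (S)-3-(TBS-oxy)-1-[4-(TBS-oxy)phenyl]hex-5-ene | C=CC[C@@H](O[Si](C)(C)C(C)(C)C)CCc1ccc(O[Si](C)(C)C(C)(C)C)cc1 | intermediate
7 | acrylic acid | C=CC(=O)O | starting material
8 | (2E,5S)-5-(TBS-oxy)-7-[4-(TBS-oxy)phenyl]hept-2-enoic acid | OC(=O)/C=C/C[C@@H](O[Si](C)(C)C(C)(C)C)CCc1ccc(O[Si](C)(C)C(C)(C)C)cc1 | intermediate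
9 | (3S)-1-[4-(TBS-oxy)phenyl]hex-5-en-3-yl (2E,5S)-5-(TBS-oxy)-7-[4-(TBS-oxy)phenyl]hept-2-enoate | C=CC[C@@H](OC(=O)/C=C/C[C@@H](O[Si](C)(C)C(C)(C)C)CCc1ccc(O[Si](C)(C)C(C)(C)C)cc1)CCc1ccc(O[Si](C)(C)C(C)(C)C)cc1 | intermediate
10 | secondary ozonide (1,2,4-trioxolane) of the terminal alkene of 9 | C1OC(C[C@@H](OC(=O)/C=C/C[C@@H](O[Si](C)(C)C(C)(C)C)CCc2ccc(O[Si](C)(C)C(C)(C)C)cc2)CCc2ccc(O[Si](C)(C)C(C)(C)C)cc2)OO1 | intermediate
11 | (3S)-1-oxo-5-[4-(TBS-oxy)phenyl]pentan-3-yl (2E,5S)-5-(TBS-oxy)-7-[4-(TBS-oxy)phenyl]hept-2-enoate | O=CC[C@@H](OC(=O)/C=C/C[C@@H](O[Si](C)(C)C(C)(C)C)CCc1ccc(O[Si](C)(C)C(C)(C)C)cc1)CCc1ccc(O[Si](C)(C)C(C)(C)C)cc1 | intermediate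
12 | tert-butyl(4-ethynylphenoxy)dimethylsilane | C#Cc1ccc(O[Si](C)(C)C(C)(C)C)cc1 | starting material
13 | 2-[(E)-2-[4-(TBS-oxy)phenyl]ethenyl]-1,3,2-benzodioxaborole | CC(C)(C)[Si](C)(C)Oc1ccc(/C=C/B2Oc3ccccc3O2)cc1 | intermediate
14 | [(E)-2-[4-(TBS-oxy)phenyl]ethenyl]boronic acid | CC(C)(C)[Si](C)(C)Oc1ccc(/C=C/B(O)O)cc1 | intermediate
15 | O-bound (Z)-enolate of monovalent rhodium formed by styryl transfer to C3′ of 11, (3′S), BINAP on rhodium not drawn | O=CC[C@@H](O/C(O[Rh])=C/[C@H](/C=C/c1ccc(O[Si](C)(C)C(C)(C)C)cc1)C[C@@H](O[Si](C)(C)C(C)(C)C)CCc1ccc(O[Si](C)(C)C(C)(C)C)cc1)CCc1ccc(O[Si](C)(C)C(C)(C)C)cc1 | intermediate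
16 | (3S,4S,6S)-4-hydroxy-3-[(1E,3S,5S)-5-(TBS-oxy)-1,7-bis[4-(TBS-oxy)phenyl]hept-1-en-3-yl]-6-[2-[4-(TBS-oxy)phenyl]ethyl]oxan-2-one | CC(C)(C)[Si](C)(C)Oc1ccc(/C=C/[C@H](C[C@@H](O[Si](C)(C)C(C)(C)C)CCc2ccc(O[Si](C)(C)C(C)(C)C)cc2)[C@@H]2C(=O)O[C@@H](CCc3ccc(O[Si](C)(C)C(C)(C)C)cc3)C[C@@H]2O)cc1 | intermediate
17 | (3S,4S,6S)-4-(TBS-oxy) ether of 16 | CC(C)(C)[Si](C)(C)Oc1ccc(/C=C/[C@H](C[C@@H](O[Si](C)(C)C(C)(C)C)CCc2ccc(O[Si](C)(C)C(C)(C)C)cc2)[C@@H]2C(=O)O[C@@H](CCc3ccc(O[Si](C)(C)C(C)(C)C)cc3)C[C@@H]2O[Si](C)(C)C(C)(C)C)cc1 | intermediate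
18 | (4-bromophenoxy)(tert-butyl)dimethylsilane | CC(C)(C)[Si](C)(C)Oc1ccc(Br)cc1 | starting material
19 | (3S,4S,6S)-2-aryl lactol (oxan-2-ol, anomer mixture) from 17 | CC(C)(C)[Si](C)(C)Oc1ccc(/C=C/[C@H](C[C@@H](O[Si](C)(C)C(C)(C)C)CCc2ccc(O[Si](C)(C)C(C)(C)C)cc2)[C@@H]2C(O)(c3ccc(O[Si](C)(C)C(C)(C)C)cc3)O[C@@H](CCc3ccc(O[Si](C)(C)C(C)(C)C)cc3)C[C@@H]2O[Si](C)(C)C(C)(C)C)cc1 | intermediate
20 | 2-aryl cyclic oxocarbenium triflate from 19 | CC(C)(C)[Si](C)(C)Oc1ccc(/C=C/[C@H](C[C@@H](O[Si](C)(C)C(C)(C)C)CCc2ccc(O[Si](C)(C)C(C)(C)C)cc2)[C@@H]2C(c3ccc(O[Si](C)(C)C(C)(C)C)cc3)=[O+][C@@H](CCc3ccc(O[Si](C)(C)C(C)(C)C)cc3)C[C@@H]2O[Si](C)(C)C(C)(C)C)cc1.[O-]S(=O)(=O)C(F)(F)F | intermediate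
21 | (2S,3R,4S,6S)-hexa-TBS ether of blepharocalyxin C | CC(C)(C)[Si](C)(C)Oc1ccc(/C=C/[C@H](C[C@@H](O[Si](C)(C)C(C)(C)C)CCc2ccc(O[Si](C)(C)C(C)(C)C)cc2)[C@@H]2[C@@H](c3ccc(O[Si](C)(C)C(C)(C)C)cc3)O[C@@H](CCc3ccc(O[Si](C)(C)C(C)(C)C)cc3)C[C@@H]2O[Si](C)(C)C(C)(C)C)cc1 | intermediate
22 | blepharocalyxin C, (2S,3S,4S,6S)-2-(4-hydroxyphenyl)-6-[2-(4-hydroxyphenyl)ethyl]-3-[(1E,3S,5S)-5-hydroxy-1,7-bis(4-hydroxyphenyl)hept-1-en-3-yl]oxan-4-ol | Oc1ccc(/C=C/[C@H](C[C@@H](O)CCc2ccc(O)cc2)[C@@H]2[C@@H](c3ccc(O)cc3)O[C@@H](CCc3ccc(O)cc3)C[C@@H]2O)cc1 | target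

**Step count**

Total: 12 steps. Longest linear sequence: 11 steps (steps 1–6 and 8–12); step 7 is a one-step side branch.

**Steps most likely to fail**

1. Step 8 (Proposed new method). The alkenylrhodium may add directly to the aldehyde. The rhodium enolate may be protonated before it aldolises. The β-acyloxy aldehyde may lose the carboxylate by β-elimination. The aldol may also proceed through a non-chelated transition state with poor facial control at C3 and C4. The fallback uses known chemistry, sets out from 11 and comes back at 16. The aldehyde of 11 is masked with HC(OMe)3 and PPTS in MeOH to give the dimethyl acetal F1. A Hayashi–Miyaura addition of 14 with [Rh(OH)((S)-binap)]2 in dioxane/H2O at 50 °C then sets C3′ and gives the β-styryl ester F2. Enolisation with LiN(SiMe3)2 and Me3SiCl at −78 °C followed by NBS gives the α-bromo ester F3 as an epimer mixture. Hydrolysis of the acetal with LiBF4 in wet MeCN frees the bromo aldehyde F4. SmI2 in THF at −78 °C then closes the same C3–C4 bond by an intramolecular Reformatsky reaction, whose enolate of trivalent samarium chelates the aldehyde and should give 16.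

2. Step 10. The aryllithium may act as a base toward the hindered lactone, and enolisation at C3 would be followed by β-elimination of the C4 silyloxy group or by epimerisation. The fallback sets out from 17 and comes back at 21, bypassing 19. Reduction with i-Bu2AlH at −78 °C and acetylation of the aluminium hemiacetal in the same flask (Ac2O, pyridine, DMAP) give the anomeric acetate F5 without any basic carbon nucleophile. A Friedel–Crafts C-arylation with tert-butyldimethyl(phenoxy)silane and BF3·OEt2 in CH2Cl2 at −40 to 0 °C then introduces the aryl group at its para position. Reversible ionisation of the electron-rich benzylic ether should equilibrate the product to the equatorial aryl isomer 21.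

3. Step 11. Hydride delivery may be slowed or diverted to the other face because the axial C4 silyloxy group is syn-axial to the incoming silane, and the oxocarbenium ion may lose the C3 proton to give an enol ether. The fallback sets out from 19 and comes back at 21. NaBH4 in THF/MeOH at 0 °C reduces the ring-opened hydroxy ketone tautomer of 19 to the diol F6. Catalytic TsOH in CH2Cl2 at 0 °C then ionises the p-silyloxybenzylic alcohol, and ring closure by the C6 hydroxyl under thermodynamic control should give the 2,6-cis oxane 21.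

**Further compounds**

F1 | step 8 | dimethyl acetal of 11, (3S)-1,1-dimethoxy-5-[4-(TBS-oxy)phenyl]pentan-3-yl (2E,5S)-5-(TBS-oxy)-7-[4-(TBS-oxy)phenyl]hept-2-enoate | COC(OC)C[C@@H](OC(=O)/C=C/C[C@@H](O[Si](C)(C)C(C)(C)C)CCc1ccc(O[Si](C)(C)C(C)(C)C)cc1)CCc1ccc(O[Si](C)(C)C(C)(C)C)cc1
F2 | step 8 | β-styryl ester, conjugate adduct of F1 with the C3′ centre set | COC(OC)C[C@@H](OC(=O)C[C@H](/C=C/c1ccc(O[Si](C)(C)C(C)(C)C)cc1)C[C@@H](O[Si](C)(C)C(C)(C)C)CCc1ccc(O[Si](C)(C)C(C)(C)C)cc1)CCc1ccc(O[Si](C)(C)C(C)(C)C)cc1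
F3 | step 8 | α-bromo ester from F2 (epimers at the bromine-bearing carbon) | COC(OC)C[C@@H](OC(=O)C(Br)[C@H](/C=C/c1ccc(O[Si](C)(C)C(C)(C)C)cc1)C[C@@H](O[Si](C)(C)C(C)(C)C)CCc1ccc(O[Si](C)(C)C(C)(C)C)cc1)CCc1ccc(O[Si](C)(C)C(C)(C)C)cc1
F4 | step 8 | bromo aldehyde from F3 | O=CC[C@@H](OC(=O)C(Br)[C@H](/C=C/c1ccc(O[Si](C)(C)C(C)(C)C)cc1)C[C@@H](O[Si](C)(C)C(C)(C)C)CCc1ccc(O[Si](C)(C)C(C)(C)C)cc1)CCc1ccc(O[Si](C)(C)C(C)(C)C)cc1
F5 | step 10 | anomeric acetate (oxan-2-yl acetate, anomer mixture) from 17 | CC(C)(C)[Si](C)(C)Oc1ccc(/C=C/[C@H](C[C@@H](O[Si](C)(C)C(C)(C)C)CCc2ccc(O[Si](C)(C)C(C)(C)C)cc2)[C@@H]2C(OC(C)=O)O[C@@H](CCc3ccc(O[Si](C)(C)C(C)(C)C)cc3)C[C@@H]2O[Si](C)(C)C(C)(C)C)cc1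
F6 | step 11 | ring-opened diol from 19 (benzylic carbinol epimers) | CC(C)(C)[Si](C)(C)Oc1ccc(/C=C/[C@H](C[C@@H](O[Si](C)(C)C(C)(C)C)CCc2ccc(O[Si](C)(C)C(C)(C)C)cc2)[C@H](C(O)c2ccc(O[Si](C)(C)C(C)(C)C)cc2)[C@@H](O[Si](C)(C)C(C)(C)C)C[C@@H](O)CCc2ccc(O[Si](C)(C)C(C)(C)C)cc2)cc1
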